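## The problem

Catechin 5,7-di-O-gallate is a flavan. Ring C, a dihydropyran, is fused to the phloroglucinol-type ring A through C4a and C8a, carries the catechol ring B on C2 and a free secondary hydroxyl on C3, and only the ring A oxygens on C5 and C7 are esterified by gallic acid. The two adjacent stereocentres, C2 (R) and C3 (S), are trans. C3 is the carbinol carbon of a 3-aryllactic acid and can be bought; once in place it can steer C2 in a ring closure, because the half-chair with both substituents equatorial is favoured. Before ring C exists the two ortho oxygens of ring A are equivalent, so one must become O1 and the other an ester, while O3 must stay free of acyl groups. The aryl gallate esters are cleaved or shifted by alkoxide, hydroxide and hydride, the nine free hydroxyls oxidise in air under base, and the benzylic C2–O1 bond ionises under acid and epimerises C2, so the last step has to be neutral. The handle for ring closure is that C2 is a methylene benzylic to ring B and para to O4': loss of two electrons and a proton gives a cation stabilised as a para-quinone-methide oxocarbenium ion. The nucleophile that must capture it, the C8a hydroxyl, sits on ring A, which the two gallate esters meta to that hydroxyl make hard to oxidise.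

## Retrosynthesis

**18 ⇒ 17.** The nine O–CH2Ph bonds of perbenzylated flavan 17 are cut last. Benzyl ethers are preferred to silyl ethers or acetals because hydrogenolysis is neutral and spares aryl esters, whereas fluoride, base or acid would shift or cleave the gallates or ionise C2–O1. Precursor 17 has no free phenol and can be handled in air. The forward reaction must remove the slow secondary C3 benzyl ether without opening the benzylic C2–O1 bond.

**17 ⇒ 16.** The O1–C2 bond is cut to give 1,3-diarylpropan-2-ol ether 16, which has a free C8a hydroxyl and an unfunctionalised C2 methylene. A cut at C4–C4a would need a nucleophilic ring A and so excludes the gallates. A cut at O1–C8a would need an aryl halide and a C2 carbinol. A Mitsunobu closure at C2 would need a second stereocentre to be made and inverted. The C–H closure removes one ring and one stereocentre and leaves C3 as the only source of chirality. It requires oxidation at ring B alone, capture of the cation trans to the C3 benzyloxy group, and no further oxidation of 17.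

**16 ⇒ 12.** The two C4–H bonds are traced back to a C4 ketone and the free C8a hydroxyl to a third gallate ester, giving triester ketone 12. Selective diacylation of an alkylphloroglucinol cannot distinguish the ortho hydroxyls. In 12 both ortho esters are equivalent, and the borohydride deoxygenation itself uses one of them as the leaving group, so exactly one ortho phenol is set free. An acid-mediated deoxygenation of a chelated diester was set aside for the main line because it places a cation at C4 next to C3 on a deactivated ring. The forward step must reduce the ketone faster than the aryl esters.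

**12 ⇒ 9 + 11.** Three ester C–O bonds are cut to trihydroxyphenyl ketone 9 and three molecules of acid chloride 11, made from commercial acid 10. Exhaustive acylation needs no selectivity, and the precursor is much smaller.

**9 ⇒ 8 ⇒ 4 + 7.** The C4–C4a bond is cut between Weinreb amide 4 and aryllithium 7, which comes from tris-MOM ether 6 and phloroglucinol 5. Ketone 8 is the MOM-protected form of 9. Friedel–Crafts acylation of 5 with an α-benzyloxy acid chloride was rejected: α-alkoxy acylium ions lose CO, the Lewis acid strips benzyl ethers, and the α-centre can epimerise. The chelated tetrahedral intermediate of the Weinreb route holds C3 until work-up.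

**4 ⇒ 3 ⇒ 2 ⇒ 1.** Amide 4 comes from benzyl ester 3, which comes from hydroxy ester 2 and sodium danshensu 1 by two benzylations. The carboxyl carbon of 1 becomes C4, its carbinol carbon C3, its methylene C2 and its catechol ring B, so the absolute configuration and ring B are bought together.

## Roads not taken

**Alternative 1: sulfur-ylide epoxidation across C2–C3.** The cut is C2–C3. A chiral sulfonium ylide made from 3,4-bis(benzyloxy)benzyl bromide A1 would add to 2-[2,4,6-tris(methoxymethoxy)phenyl]acetaldehyde A2 and close to trans-epoxide A3. Acid would then remove the MOM groups and let the C8a hydroxyl open the epoxide at C2 with inversion, giving the 2,3-trans flavan-3-ol.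
- Merits: it is convergent, both stereocentres are set by the reagent in one C–C bond formation, and the flavan core is reached in fewer linear steps than in the chosen plan. In these respects it is better.
- Weak points: A2 is a hindered, enolisable arylacetaldehyde, and ylide epoxidations are most selective with non-enolisable aldehydes. The epoxide of A3 carries a 3,4-dialkoxyphenyl group, so its acid opening passes through the same quinone-methide cation as the chosen ring closure, and strict inversion is not assured. After closure the 5-, 7- and 3-hydroxyls are all free, and the phenols must be galloylated without touching O3.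
- Comparison: the chosen plan has the gallates on ring A before ring C exists, keeps O3 as a benzyl ether throughout, and takes C3 from the chiral pool instead of a stoichiometric chiral sulfide.

**Alternative 2: ring-closing metathesis at C3=C4.** The cut is the C3–C4 bond, formed as an alkene. Chiral allyl aryl ether A4 would be closed with second-generation Grubbs catalyst to flav-3-ene A5. Hydroboration–oxidation anti to the C2 aryl group would then set C3.
- Merits: metathesis to 2H-chromenes is robust, and hydroboration of flav-3-enes is a dependable way to the 2,3-trans 3-ol. Its diastereoselectivity should exceed that of a cation capture, so on that point this road is better.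
- Weak points: the C2 stereocentre of A4 is a benzylic, allylic aryl ether that is hard to make without ionisation or allylic transposition. 2-Aryl-2H-chromenes such as A5 can racemise by reversible electrocyclic ring opening. After hydroboration, O3 must be protected and both MOM groups exchanged for gallates, about four further steps.
- Comparison: the chosen plan secures the absolute configuration from the pool and avoids any protecting-group exchange on ring A.

**Alternative 3: epoxy-arene Friedel–Crafts closure at C4–C4a.** The cut is C4–C4a. In epoxy ether A6 both stereocentres and the O1–C2 bond are already in place. A Lewis acid such as BF3·OEt2 would make the ring A carbon ortho to the ether oxygen attack the terminal epoxide carbon in a 6-endo opening, giving A7 with a free 3-hydroxyl.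
- Merits: the ring closure creates no stereocentre, so the stereochemistry of ring C is more secure here than in the chosen plan. A7 also has O3 differentiated from O5 and O7.
- Weak points: the arene must be electron-rich, so the gallates cannot be present and allyl ethers stand in for them. The endgame therefore needs protection of O3, removal of the allyl groups with Pd(PPh3)4, galloylation and hydrogenolysis. The benzylic C2–O1 ether of A6 can ionise under the Lewis acid, 5-exo opening competes, and making A6 by Mitsunobu etherification of an electron-rich benzylic alcohol may leak through a cation.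
- Comparison: the chosen plan has a one-step endgame and needs no catalyst- or reagent-derived stereocentre.

Key step: step 10

Assumption: commercial sodium danshensu is the natural (R)-enantiomer. Its carbinol carbon becomes C3 with unchanged spatial arrangement; the descriptor is R in the open-chain intermediates and S in the flavan only because the CIP ranking of its two carbon neighbours changes. Flavan numbering is used for chain atoms throughout.

## Route

Step 1
Reactants: 1 sodium danshensu, sodium (R)-3-(3,4-dihydroxyphenyl)-2-hydroxypropanoate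
Product: 2 benzyl (R)-3-[3,4-bis(benzyloxy)phenyl]-2-hydroxypropanoate
Conditions: BnBr (3.3 equiv), K2CO3, DMF, rt, N2
Reagents that add atoms: benzyl bromide, BrCc1ccccc1
Why: Williamson-type O-alkylation of the carboxylate and the two phenoxides; carbonate deprotonates neither the secondary alcohol nor the α-C–H, so the hydroxyl stays free and the stereocentre is untouched.

Step 2
Reactants: 2 benzyl (R)-3-[3,4-bis(benzyloxy)phenyl]-2-hydroxypropanoate
Product: 3 benzyl (R)-2-(benzyloxy)-3-[3,4-bis(benzyloxy)phenyl]propanoate
Conditions: BnBr, Ag2O, CH2Cl2, rt, dark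
Reagents that add atoms: benzyl bromide, BrCc1ccccc1
Why: Purdie-type Ag2O-promoted O-benzylation of an α-hydroxy ester, which involves no free alkoxide or enolate and so should not epimerise the α-centre.

Step 3
Reactants: 3 benzyl (R)-2-(benzyloxy)-3-[3,4-bis(benzyloxy)phenyl]propanoate
Product: 4 (R)-2-(benzyloxy)-3-[3,4-bis(benzyloxy)phenyl]-N-methoxy-N-methylpropanamide
Conditions: MeNH(OMe)·HCl, iPrMgCl, THF, −20 to 0 °C
Reagents that add atoms: N,O-dimethylhydroxylamine hydrochloride, CNOC.Cl
Why: Weinreb amide synthesis by direct aminolysis of the ester with the magnesium amide; the amide anion is a poor base towards the α-alkoxy C–H at low temperature, so the configuration is kept.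

Step 4
Reactants: 5 phloroglucinol
Product: 6 1,3,5-tris(methoxymethoxy)benzene
Conditions: NaH, MOMCl, DMF, 0 °C to rt
Reagents that add atoms: chloromethyl methyl ether, COCCl
Why: Threefold O-alkylation of the phenoxides; the MOM ethers protect ring A and direct the lithiation of the next step.

Step 5
Reactants: 6 1,3,5-tris(methoxymethoxy)benzene; 4 (R)-2-(benzyloxy)-3-[3,4-bis(benzyloxy)phenyl]-N-methoxy-N-methylpropanamide
Product: 8 (R)-2-(benzyloxy)-3-[3,4-bis(benzyloxy)phenyl]-1-[2,4,6-tris(methoxymethoxy)phenyl]propan-1-one, via 2,4,6-tris(methoxymethoxy)phenyllithium 7 (not isolated)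
Conditions: 6, n-BuLi, THF, 0 °C; then 4, −78 to 0 °C; aq. NH4Cl
Reagents that add atoms: none
Why: Directed ortho-lithiation between two MOM ethers, then Weinreb ketone synthesis forming C4–C4a; the chelated tetrahedral intermediate prevents over-addition and hides the ketone from the basic aryllithium until work-up, which protects C3.

Step 6
Reactants: 8 (R)-2-(benzyloxy)-3-[3,4-bis(benzyloxy)phenyl]-1-[2,4,6-tris(methoxymethoxy)phenyl]propan-1-one
Product: 9 (R)-2-(benzyloxy)-3-[3,4-bis(benzyloxy)phenyl]-1-(2,4,6-trihydroxyphenyl)propan-1-one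
Conditions: HCl (3 M aq.), MeOH/THF, 45 °C
Reagents that add atoms: none
Why: Acid-catalysed acetal exchange removes the three MOM groups; benzyl ethers are stable to dilute HCl, and the strongly hydrogen-bonded acylphloroglucinol carbonyl enolises poorly towards C3.

Step 7
Reactants: 10 3,4,5-tris(benzyloxy)benzoic acid
Product: 11 3,4,5-tris(benzyloxy)benzoyl chloride
Conditions: (COCl)2, DMF (cat.), CH2Cl2, 0 °C to rt
Reagents that add atoms: oxalyl chloride, ClC(=O)C(=O)Cl
Why: Standard acid chloride formation through the Vilsmeier-type chloroiminium catalyst; all by-products are gases.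

Step 8
Reactants: 9 (R)-2-(benzyloxy)-3-[3,4-bis(benzyloxy)phenyl]-1-(2,4,6-trihydroxyphenyl)propan-1-one; 11 3,4,5-tris(benzyloxy)benzoyl chloride
Product: 12 2-[(2R)-2-(benzyloxy)-3-[3,4-bis(benzyloxy)phenyl]propanoyl]benzene-1,3,5-triyl tris[3,4,5-tris(benzyloxy)benzoate]
Conditions: 11 (3.5 equiv, three of which are taken up), pyridine, DMAP (cat.), CH2Cl2, 0 °C to rt
Reagents that add atoms: 3,4,5-tris(benzyloxy)benzoyl chloride (second equivalent of 11), ClC(=O)c1cc(OCc2ccccc2)c(OCc2ccccc2)c(OCc2ccccc2)c1; 3,4,5-tris(benzyloxy)benzoyl chloride (third equivalent of 11), ClC(=O)c1cc(OCc2ccccc2)c(OCc2ccccc2)c(OCc2ccccc2)c1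
Why: DMAP-catalysed acyl transfer of three molecules of 11, one to each phenol of 9 including the chelated one, so no selectivity is needed; pyridine is too weak a base to enolise the α-alkoxy ketone or to start a Baker–Venkataraman acyl shift.

Step 9
Reactants: 12 2-[(2R)-2-(benzyloxy)-3-[3,4-bis(benzyloxy)phenyl]propanoyl]benzene-1,3,5-triyl tris[3,4,5-tris(benzyloxy)benzoate]
Product: 16 4-[(2R)-2-(benzyloxy)-3-[3,4-bis(benzyloxy)phenyl]propyl]-5-hydroxy-1,3-phenylene bis[3,4,5-tris(benzyloxy)benzoate], via C4 carbinol 13 (not isolated), via acyl-shifted benzylic gallate 14 (not isolated), via ortho-quinone methide 15 (not isolated)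
Conditions: NaBH4, THF/H2O, 0 °C to rt; then aq. NH4Cl
Reagents that add atoms: none
Why: Borohydride deoxygenation of an ortho-acyloxyaryl ketone, the reaction type behind the ethyl carbonate/NaBH4 reduction of ortho-hydroxyaryl ketones: hydride gives alkoxide 13, a 1,5 O-to-O acyl shift frees a phenoxide (14), which expels the benzylic carboxylate to give 15, and a second hydride adds at C4. The two ortho esters of 12 are equivalent, so either shift gives the same phenol 16 and the ring A oxygens are told apart without selective acylation; C3 is not involved.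

Step 10
Reactants: 16 4-[(2R)-2-(benzyloxy)-3-[3,4-bis(benzyloxy)phenyl]propyl]-5-hydroxy-1,3-phenylene bis[3,4,5-tris(benzyloxy)benzoate]
Product: 17 (2R,3S)-3-(benzyloxy)-2-[3,4-bis(benzyloxy)phenyl]-3,4-dihydro-2H-chromene-5,7-diyl bis[3,4,5-tris(benzyloxy)benzoate]
Conditions: constant-current electrolysis, undivided cell, graphite anode, Pt cathode, n-Bu4NBF4, CH2Cl2/HFIP (4:1), about 2 F/mol, rt
Reagents that add atoms: none
Why: Proposed new method: the anode should take an electron from ring B, the only alkyl-dialkoxybenzene in 16 (each gallate ring carries an acyl group, ring A has two acyloxy groups meta to its hydroxyl, and without added base no phenoxide is present); the radical cation loses a C2 proton, the benzylic radical is oxidised again, and the C8a hydroxyl captures the para-quinone-methide oxocarbenium ion to form O1–C2. The closest known reaction types are the DDQ-mediated oxidative cyclisation of 1-(2-hydroxyphenyl)-3-arylpropanes to flavans and the anodic benzylic C–H alkoxylation of alkoxy-substituted alkylbenzenes; new here is the intramolecular phenol capture at an electrode next to an oxygen-bearing C3. Ring C closes in a 6-exo-trig mode, C2 being the exocyclic end of the C2=C1' bond of the quinone methide. C2 is set under substrate control by C3: in the chair-like transition state the ring B aryl group and the C3 benzyloxy group are both equatorial, which leads to the 2,3-trans (2R,3S) isomer; the preference is expected to be moderate and the cis epimer would be removed by chromatography. Site selectivity for C2–H over C4–H follows from C4 being benzylic only to the acyl-deactivated ring A, and over the O-benzyl methylenes from the faster deprotonation of ring-bound alkyl groups in alkoxyarene radical cations. Over-oxidation of 17 is held back by limiting the charge to about 2 F/mol and by the inductive effect of the new aryloxy group on C2; HFIP stabilises the radical cation, and if it captures the cation first the benzylic ether formed can ionise again to the same ion.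

Step 11
Reactants: 17 (2R,3S)-3-(benzyloxy)-2-[3,4-bis(benzyloxy)phenyl]-3,4-dihydro-2H-chromene-5,7-diyl bis[3,4,5-tris(benzyloxy)benzoate]
Product: 18 catechin 5,7-di-O-gallate, (2R,3S)-2-(3,4-dihydroxyphenyl)-3-hydroxy-3,4-dihydro-2H-chromene-5,7-diyl bis(3,4,5-trihydroxybenzoate)
Conditions: H2 (1 atm), Pd(OH)2/C, THF/MeOH, rt
Reagents that add atoms: none
Why: Global hydrogenolysis of the eight aryl benzyl ethers and the C3 alkyl benzyl ether under neutral conditions, which leave the aryl esters in place and set no stereocentre; both stereocentres are carried over from 17.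

## Compound list

1 | sodium danshensu, sodium (R)-3-(3,4-dihydroxyphenyl)-2-hydroxypropanoate | [Na+].[O-]C(=O)[C@H](O)Cc1ccc(O)c(O)c1 | starting material
2 | benzyl (R)-3-[3,4-bis(benzyloxy)phenyl]-2-hydroxypropanoate | O=C(OCc1ccccc1)[C@H](O)Cc1ccc(OCc2ccccc2)c(OCc2ccccc2)c1 | intermediate
3 | benzyl (R)-2-(benzyloxy)-3-[3,4-bis(benzyloxy)phenyl]propanoate | O=C(OCc1ccccc1)[C@H](OCc1ccccc1)Cc1ccc(OCc2ccccc2)c(OCc2ccccc2)c1 | intermediate
4 | (R)-2-(benzyloxy)-3-[3,4-bis(benzyloxy)phenyl]-N-methoxy-N-methylpropanamide | CON(C)C(=O)[C@H](OCc1ccccc1)Cc1ccc(OCc2ccccc2)c(OCc2ccccc2)c1 | intermediate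
5 | phloroglucinol | Oc1cc(O)cc(O)c1 | starting material
6 | 1,3,5-tris(methoxymethoxy)benzene | COCOc1cc(OCOC)cc(OCOC)c1 | intermediate
7 | 2,4,6-tris(methoxymethoxy)phenyllithium | [Li]c1c(OCOC)cc(OCOC)cc1OCOC | intermediate (not isolated)
8 | (R)-2-(benzyloxy)-3-[3,4-bis(benzyloxy)phenyl]-1-[2,4,6-tris(methoxymethoxy)phenyl]propan-1-one | O=C(c1c(OCOC)cc(OCOC)cc1OCOC)[C@H](OCc1ccccc1)Cc1ccc(OCc2ccccc2)c(OCc2ccccc2)c1 | intermediate
9 | (R)-2-(benzyloxy)-3-[3,4-bis(benzyloxy)phenyl]-1-(2,4,6-trihydroxyphenyl)propan-1-one | O=C(c1c(O)cc(O)cc1O)[C@H](OCc1ccccc1)Cc1ccc(OCc2ccccc2)c(OCc2ccccc2)c1 | intermediate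
10 | 3,4,5-tris(benzyloxy)benzoic acid | OC(=O)c1cc(OCc2ccccc2)c(OCc2ccccc2)c(OCc2ccccc2)c1 | starting material
11 | 3,4,5-tris(benzyloxy)benzoyl chloride | ClC(=O)c1cc(OCc2ccccc2)c(OCc2ccccc2)c(OCc2ccccc2)c1 | intermediate
12 | 2-[(2R)-2-(benzyloxy)-3-[3,4-bis(benzyloxy)phenyl]propanoyl]benzene-1,3,5-triyl tris[3,4,5-tris(benzyloxy)benzoate] | O=C(c1c(OC(=O)c2cc(OCc3ccccc3)c(OCc3ccccc3)c(OCc3ccccc3)c2)cc(OC(=O)c2cc(OCc3ccccc3)c(OCc3ccccc3)c(OCc3ccccc3)c2)cc1OC(=O)c1cc(OCc2ccccc2)c(OCc2ccccc2)c(OCc2ccccc2)c1)[C@H](OCc1ccccc1)Cc1ccc(OCc2ccccc2)c(OCc2ccccc2)c1 | intermediate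
13 | (2R)-2-(benzyloxy)-3-[3,4-bis(benzyloxy)phenyl]-1-{2,4,6-tris[3,4,5-tris(benzyloxy)benzoyloxy]phenyl}propan-1-ol (C4 carbinol, both C4 epimers, present as alkoxide) | OC(c1c(OC(=O)c2cc(OCc3ccccc3)c(OCc3ccccc3)c(OCc3ccccc3)c2)cc(OC(=O)c2cc(OCc3ccccc3)c(OCc3ccccc3)c(OCc3ccccc3)c2)cc1OC(=O)c1cc(OCc2ccccc2)c(OCc2ccccc2)c(OCc2ccccc2)c1)[C@H](OCc1ccccc1)Cc1ccc(OCc2ccccc2)c(OCc2ccccc2)c1 | intermediate (not isolated)
14 | (2R)-2-(benzyloxy)-3-[3,4-bis(benzyloxy)phenyl]-1-{2-hydroxy-4,6-bis[3,4,5-tris(benzyloxy)benzoyloxy]phenyl}propyl 3,4,5-tris(benzyloxy)benzoate (both C4 epimers, present as phenoxide) | O=C(OC(c1c(O)cc(OC(=O)c2cc(OCc3ccccc3)c(OCc3ccccc3)c(OCc3ccccc3)c2)cc1OC(=O)c1cc(OCc2ccccc2)c(OCc2ccccc2)c(OCc2ccccc2)c1)[C@H](OCc1ccccc1)Cc1ccc(OCc2ccccc2)c(OCc2ccccc2)c1)c1cc(OCc2ccccc2)c(OCc2ccccc2)c(OCc2ccccc2)c1 | intermediate (not isolated)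
15 | 6-[(2R)-2-(benzyloxy)-3-[3,4-bis(benzyloxy)phenyl]propylidene]-3,5-bis[3,4,5-tris(benzyloxy)benzoyloxy]cyclohexa-2,4-dien-1-one (ortho-quinone methide, alkene geometry undefined) | O=C1C=C(OC(=O)c2cc(OCc3ccccc3)c(OCc3ccccc3)c(OCc3ccccc3)c2)C=C(OC(=O)c2cc(OCc3ccccc3)c(OCc3ccccc3)c(OCc3ccccc3)c2)C1=C[C@H](OCc1ccccc1)Cc1ccc(OCc2ccccc2)c(OCc2ccccc2)c1 | intermediate (not isolated)
16 | 4-[(2R)-2-(benzyloxy)-3-[3,4-bis(benzyloxy)phenyl]propyl]-5-hydroxy-1,3-phenylene bis[3,4,5-tris(benzyloxy)benzoate] | O=C(Oc1cc(O)c(C[C@H](OCc2ccccc2)Cc2ccc(OCc3ccccc3)c(OCc3ccccc3)c2)c(OC(=O)c2cc(OCc3ccccc3)c(OCc3ccccc3)c(OCc3ccccc3)c2)c1)c1cc(OCc2ccccc2)c(OCc2ccccc2)c(OCc2ccccc2)c1 | intermediate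
17 | (2R,3S)-3-(benzyloxy)-2-[3,4-bis(benzyloxy)phenyl]-3,4-dihydro-2H-chromene-5,7-diyl bis[3,4,5-tris(benzyloxy)benzoate] | O=C(Oc1cc(OC(=O)c2cc(OCc3ccccc3)c(OCc3ccccc3)c(OCc3ccccc3)c2)c2c(c1)O[C@H](c1ccc(OCc3ccccc3)c(OCc3ccccc3)c1)[C@@H](OCc1ccccc1)C2)c1cc(OCc2ccccc2)c(OCc2ccccc2)c(OCc2ccccc2)c1 | intermediate
18 | catechin 5,7-di-O-gallate, (2R,3S)-2-(3,4-dihydroxyphenyl)-3-hydroxy-3,4-dihydro-2H-chromene-5,7-diyl bis(3,4,5-trihydroxybenzoate) | O=C(Oc1cc(OC(=O)c2cc(O)c(O)c(O)c2)c2c(c1)O[C@H](c1ccc(O)c(O)c1)[C@@H](O)C2)c1cc(O)c(O)c(O)c1 | target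

## Step count and least certain steps

Total: 11 steps. Longest linear sequence: 9 steps (steps 1, 2, 3, 5, 6, 8, 9, 10, 11).

**Step 10 (key step, new method).** The most likely failures are further oxidation of 17 at C2, because its ring B has almost the same potential as that of 16, and poor facial selectivity in the capture of a planar cation. Anodic loss of a ring B benzyl group and loss of the C3 proton from the cation to give an enol ether are further possibilities. Fallback with known chemistry: 16 is treated with DDQ in dry CH2Cl2 at rt. This is the established oxidative cyclisation of 1-(2-hydroxyphenyl)-3-arylpropanes, in which the quinone abstracts hydride from C2 within a charge-transfer complex with ring B and the phenol closes the ring. It sets out from 16 and returns at 17 without any new compound (F0).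

**Step 9.** The most likely failures are attack of hydride or hydroxide on the two aryl esters that must remain, and slow expulsion of the benzylic carboxylate, so that the sequence stalls after the acyl shift and the phenoxide exchanges esters between molecules. Fallback: starting from 9, two equivalents of 11 (Et3N, CH2Cl2, −20 °C) acylate the para and one ortho hydroxyl while the chelated one is spared. This gives 4-[(2R)-2-(benzyloxy)-3-[3,4-bis(benzyloxy)phenyl]propanoyl]-5-hydroxy-1,3-phenylene bis[3,4,5-tris(benzyloxy)benzoate] F1. Ionic hydrogenation of its ketone (Et3SiH, TFA, CH2Cl2) returns to the route at 16 with no ester sacrificed.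

**Step 5.** The most likely failure is the hindered aryllithium acting as a base: α-deprotonation of 4 would erode the configuration at C3 and leave amide unreacted. Fallback: starting from 3, iBu2AlH (toluene, −78 °C) gives (R)-2-(benzyloxy)-3-[3,4-bis(benzyloxy)phenyl]propanal F2. The more electrophilic aldehyde takes up 7 at −78 °C to give (2R)-2-(benzyloxy)-3-[3,4-bis(benzyloxy)phenyl]-1-[2,4,6-tris(methoxymethoxy)phenyl]propan-1-ol F3 as a mixture of C4 epimers. Dess–Martin oxidation of F3 returns to the route at 8.

**Step 11.** The most likely failure is hydrogenolysis of the benzylic C2–O1 bond of ring C during the long exposure needed for the secondary C3 benzyl ether; air oxidation of the free polyphenol on isolation is a second concern. Fallback: starting from 17, non-reductive debenzylation with BCl3 and pentamethylbenzene as cation scavenger (CH2Cl2, −78 °C), a method that spares aryl esters, leads directly to 18 without any new compound (F0).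

## Further compounds

F0 | step 10 | none | none
F1 | step 9 | 4-[(2R)-2-(benzyloxy)-3-[3,4-bis(benzyloxy)phenyl]propanoyl]-5-hydroxy-1,3-phenylene bis[3,4,5-tris(benzyloxy)benzoate] | O=C(c1c(O)cc(OC(=O)c2cc(OCc3ccccc3)c(OCc3ccccc3)c(OCc3ccccc3)c2)cc1OC(=O)c1cc(OCc2ccccc2)c(OCc2ccccc2)c(OCc2ccccc2)c1)[C@H](OCc1ccccc1)Cc1ccc(OCc2ccccc2)c(OCc2ccccc2)c1
F2 | step 5 | (R)-2-(benzyloxy)-3-[3,4-bis(benzyloxy)phenyl]propanal | O=C[C@H](OCc1ccccc1)Cc1ccc(OCc2ccccc2)c(OCc2ccccc2)c1
F3 | step 5 | (2R)-2-(benzyloxy)-3-[3,4-bis(benzyloxy)phenyl]-1-[2,4,6-tris(methoxymethoxy)phenyl]propan-1-ol (both C1 epimers) | OC(c1c(OCOC)cc(OCOC)cc1OCOC)[C@H](OCc1ccccc1)Cc1ccc(OCc2ccccc2)c(OCc2ccccc2)c1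
F0 | step 11 | none | none
A1 | alternative 1 | 3,4-bis(benzyloxy)benzyl bromide | BrCc1ccc(OCc2ccccc2)c(OCc2ccccc2)c1
A2 | alternative 1 | 2-[2,4,6-tris(methoxymethoxy)phenyl]acetaldehyde | O=CCc1c(OCOC)cc(OCOC)cc1OCOC
A3 | alternative 1 | (2S,3S)-2-[3,4-bis(benzyloxy)phenyl]-3-[2,4,6-tris(methoxymethoxy)benzyl]oxirane | c1(ccc(OCc2ccccc2)c(OCc2ccccc2)c1)[C@@H]1O[C@H]1Cc1c(OCOC)cc(OCOC)cc1OCOC
A4 | alternative 2 | 1-{[(1S)-1-[3,4-bis(benzyloxy)phenyl]prop-2-en-1-yl]oxy}-3,5-bis(methoxymethoxy)-2-vinylbenzene | C=Cc1c(OCOC)cc(OCOC)cc1O[C@H](c1ccc(OCc2ccccc2)c(OCc2ccccc2)c1)C=C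
A5 | alternative 2 | (2S)-2-[3,4-bis(benzyloxy)phenyl]-5,7-bis(methoxymethoxy)-2H-chromene | COCOc1cc(OCOC)c2c(c1)O[C@H](c1ccc(OCc3ccccc3)c(OCc3ccccc3)c1)C=C2
A6 | alternative 3 | (2S)-2-{(R)-[3,5-bis(allyloxy)phenoxy][3,4-bis(benzyloxy)phenyl]methyl}oxirane | C=CCOc1cc(OCC=C)cc(c1)O[C@H](c1ccc(OCc2ccccc2)c(OCc2ccccc2)c1)[C@@H]1CO1
A7 | alternative 3 | (2R,3S)-5,7-bis(allyloxy)-2-[3,4-bis(benzyloxy)phenyl]-3,4-dihydro-2H-chromen-3-ol | C=CCOc1cc(OCC=C)c2c(c1)O[C@H](c1ccc(OCc3ccccc3)c(OCc3ccccc3)c1)[C@@H](O)C2
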